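Z is your substrate. The flask below asks when L peaks within the time allowed, and how high.

common to all: Z 14 mM

| flask | X | J | remark | time | volume of the second phase over the first |
|---|---|---|---|---|---|
| Friday's | 7.7 mM | 0.28 mM | run made earlier |  |  |
| Wednesday's | 12 mM | 0.28 mM | run made earlier |  |  |
| flask | 15.4 mM | 0.280 mM |  | 30 min | 1.0 |

| run | time / min | L / % | Z / % |
|---|---|---|---|
| Friday's | 1.00 | 11.5 | 85.5 |
| Friday's | 2.50 | 22.6 | 69.7 |
| Friday's | 6.00 | 25.0 | 53.6 |
| Friday's | 15.0 | 11.2 | 44.0 |
| Friday's | 40.0 | 0.1 | 42.1 |
| Wednesday's | 1.00 | 17.1 | 79.3 |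
| Wednesday's | 2.50 | 33.8 | 57.1 |
| Wednesday's | 6.00 | 36.4 | 35.6 |
| Wednesday's | 15.0 | 16.2 | 20.8 |
| Wednesday's | 40.0 | 1.4 | 12.8 |

(readings scatter by 0.3 percentage points)

- the moment within 30 min at which there is most L
- the amount of L, in percent of the Z charged, at that time

- percent here means Z units held: one G counts as two
- in the second phase: X; everything else is in the first
- charges count per volume of the first phase; a concentration in a rate is the amount of a species over the volume of its own phase; every rate counts per litre of the first phase
- steps thought possible: 2 Z -> G; L -> Q; D <-> X; Z + D -> L; Z + J -> E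
- the earlier runs hold the two phases in the same ratio of volumes as the flask asked about

My own reckoning starts from the earlier runs. Friday's X and J, taken at one Z each, leave 43.0% of the Z charge, and the reading at 40.0 min is 42.1%. Wednesday's leave 12.3%, and the reading is 12.8%. On Friday, then, X is the limiting reagent.

In the flask, X and J together over Z come to 112%. Call this the reach, the share of the Z charge they can consume at one Z each. The flask's reach is above the whole charge, so you expect a surplus of 12.0%.

The forecast, holding that “each X consumes one Z”, put the peak at 44.5% at 4 min. The flask gives 44.2% at 4.09 min, so the forecast held.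

    2 Z → G (k = 7.20 × 10⁻⁴ /M/s)
    L → Q (k = 0.00250 /s)
    D ⇌ X, rate k3*([D] - [X]/K3) per volume of the first phase (partition coefficient = 0.920, kL = 0.0260 /s)
    Z + D → L (k = 0.990 /M/s)
    Z + J → E (k = 73.0 /M/s)

Without the step from L to Q, the flask's peak stands at 94.9% instead of 44.2%, the largest single effect. The flask's surplus shows at 300 min: D and X still hold 12.2% of the Z charge. The neighbour with 35 mM of Z has a reach of 44.8%, which leaves 55.2%. That neighbour holds 52% of its Z at 30.0 min, with 2.93% gone to G.

Readings and results are calculated for an exercise, and the scatter is random.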